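## The problem

The bicycle is numbered C1 (bridgehead, OMe), C2 (OAc), C3 (OMe)=C4, C5 (bridgehead, allyl), C6 (Me), C7 (aryl), C8 (ketone bridge).

Target 20 is a bicyclo[3.2.1]oct-3-en-8-one: a cyclopentanone (C1–C8–C5–C6–C7) and a cyclohexene (C1–C2–C3=C4–C5–C8) share the C1–C8–C5 unit, and both bridgeheads next to the ketone are fully substituted. It has five stereocentres, (1S,2S,5S,6R,7S). Aryl and methyl are trans on the two-carbon bridge: the aryl group is exo (towards C8) and the methyl group endo (under the enol-ether bridge). The C2 acetate is axial, on the face of the C8 bridge.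

The C6/C7 pair must carry the absolute configuration. The C7 aryl group can then steer a new substituent on C1 to the opposite face, and a chain anchored on C1 can reach C5 only on its own face, which sets C5 with allyl trans to methyl. C2 is the centre the bicycle does not control in the needed sense: hydride on a C2 ketone of the closed system is expected to enter from the C8 side and give the equatorial epimer, and the strained C8 ketone would compete, so C2 has to be set in the open chain by 1,2-induction from C1.

A second hidden demand is that the C3=C4 enol ether lies in the ring, so an open precursor needs its C4 leaving group cis to C2, the less stable alkene geometry.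

Several groups will not survive rough treatment: the methyl enol ether is acid-labile, the β-oxygenated ketone can open by retro-aldol, the allylic acetate is at risk from zerovalent palladium, the terminal alkene rules out hydrogenation and ozonolysis, and the veratryl ring is electron-rich.

The feature that makes the key step possible is ring C1–C8–C5–C6–C7: a cyclopentanone whose carbonyl lies between methoxy-bearing C1 and allyl-bearing C5, with trans substituents on C6 and C7. This is the retron of a conrotatory Nazarov closure, and the α-methoxy group gives a Lewis acid two-point binding.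

## Retrosynthesis

**20 ⇒ 19 ⇒ 18 (C2–O acyl bond, then O–Si).** The acetate goes on last because an allylic acetate should not meet zerovalent palladium or enolising base. Alcohol 19 is released from silyl ether 18. The forward steps need a buffered desilylation and a mild acylation of an axial, neopentyl-type alcohol without retro-aldol opening.

**18 ⇒ 17 (cut C4–C5).** The neighbouring cut, C1–C2 by aldol, would need the three-carbon chain on C5 first and cis to the C6 methyl group, against the normal facial bias of a C5 enolate. Cutting C4–C5 with the chain already on C1 turns that problem into a constraint of the tether. The precursor 17 is monocyclic with one quaternary centre fewer. The forward reaction is a palladium-catalysed coupling of the only possible enolate (C5) with an alkenyl triflate whose leaving group is cis to C2.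

**17 ⇒ 16 ⇒ 15 (C2–H bond).** C2 is set as an open-chain carbinol by 1,2-reduction of enone 15, not in the bicycle, for the reasons given above. The forward step must reduce the C2 carbonyl before the hindered ring ketone and on the face dictated by the C1 methoxy centre.

**15 ⇒ 13, through 14 (cut C3–C4 and O–S).** One carbon is added to the methoxyacetyl methylene of 13 by formylation. The lithium chelate 14 holds the new enolate oxygen cis to the C2 carbonyl, and sulfonylation freezes that geometry in 15. A preformed 3-halo-2-methoxyacryloyl reagent was the neighbouring choice. Its accessible isomer has the halide trans to the carbonyl and cannot close the ring. The chelate gives the needed isomer by construction and uses only catalogue reagents.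

**13 ⇒ 11 + 12 (cut C1–C2).** Acylation of the C1 enolate of 11 with methoxyacetyl chloride 12 makes the quaternary methoxy centre, anti to the C7 aryl group. The forward step needs the enolate on the methoxy side and C- over O-acylation.

**11 ⇒ 9, through 10 (cut C6–C7; key step).** The cyclopentanone with its four substituents and the trans C6/C7 pair comes from acyclic dienone 9 in one step. No other cut of the five-membered ring sets both stereocentres from alkene geometry alone. The forward reaction needs conrotation in one sense and hydride capture of the oxyallyl cation before proton loss.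

**9 ⇒ 7 + 8 (C=C).** A Horner–Wadsworth–Emmons reaction of veratraldehyde 8 with α-methoxy ketophosphonate 7 forms the enol-ether alkene with the aryl group trans to the carbonyl. The alternative, α-lithiation of a β-methoxystyrene, would need a geometrically pure enol ether and would compete with lithiation of the veratryl ring.

**7 ⇒ 5 + 6; 5 ⇒ 3 + 4; 3 ⇒ 1 + 2.** Phosphonate 6 is acylated by ester 5. Ester 5 comes from olefination of acetaldehyde 4 with allylated phosphonoacetate 3, made from 1 and allyl bromide 2. The (E) geometry of 5 puts the methyl group trans to the carbonyl, as the electrocyclisation needs.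

## Roads not taken

**Alternative 1:** The cut is C4–C5, and the closure itself is made the centrepiece: a palladium catalyst with a bulky phosphine couples the C5 enolate with an alkenyl halide on a C1-anchored chain and gives A1, which is the same compound as 18.
- Merits: one step makes quaternary C5 and the six-membered ring; only one position can enolise; the tether enforces the C5 configuration; the reaction type is well known for bridged ketones.
- Weak points: the strategy does not say where the trans aryl/methyl pair and the absolute configuration come from, so the cyclopentanone must be built by separate stepwise chemistry. It also needs C2 set beforehand and a cis alkenyl electrophile.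
- Comparison: as a ring closure it is as good as any available, and the chosen plan uses it as step 10. Alternative 1 is better in one respect: it could take its stereocentres from established asymmetric catalysis, whereas the chosen key step is untested in its asymmetric reductive form. Against that, the chosen plan builds the ring, all four substituents and both stereocentres in one step from a four-step dienone.

**Alternative 2:** The cut is C5–C6. A redox-active ester is reduced by a photoexcited ruthenium catalyst, loses CO2, and the C6 radical adds 5-exo to C5 of a cyclohexene-dione to give the 3,8-dione A2.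
- Merits: mild, neutral conditions that tolerate the acetate; radicals form congested quaternary centres well; decarboxylative Giese additions are better documented than the chosen key step.
- Weak points: the C6 radical is planar, so the methyl configuration and the face of attack at C5 rest on substrate bias alone. The precursor is a densely substituted ene-dione that already holds C1, C2 and C7, and its enantioselective synthesis is unsolved. After closure the C3 ketone must still become the methyl enol ether towards C4, with O- against C-methylation to control.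
- Comparison: Alternative 2 has the better-precedented key step and carries the acetate early. The chosen plan fixes C6/C7 by orbital symmetry and alkene geometry, and installs the enol ether in the ring-forming step.

**Alternative 3:** The cut is C1–C8. In a methoxy-cycloheptenone carrying a formyl group on C5, a metal amide enolises the C2 ketone towards C1 and the enolate adds to the aldehyde, closing both rings to give A3.
- Merits: two rings from one monocycle in a single step, with no transition metal. Here it is better than the chosen plan.
- Weak points: A3 has the oxidation pattern reversed (C8 carbinol, C2 ketone). The endgame must oxidise C8 and reduce C2 to the axial alcohol in the bicycle, where hydride is expected to favour the other face. The seven-membered precursor with quaternary C5 and the C6/C7 pair needs a long synthesis of its own.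
- Comparison: the chosen plan keeps C8 as a ketone from the start and sets C2 before closure, where 1,2-induction works in the needed sense.

Key step: step 5

Remarks on the chemistry:
- Diethyl (methoxymethyl)phosphonate 6 is taken as a catalogue reagent.
- Carbanions and enolates made by plain deprotonation are treated as activated forms of the numbered reactant; only 10 and 14, which differ in connectivity from their precursors, are numbered as unisolated intermediates.
- The α-carbons of 11 (C1, C5) and C5 of 13–17 are epimerisable and are carried as mixtures until steps 6 and 10 fix them.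
- The ligand enantiomer that gives the (6R,7S) series cannot be predicted with confidence; whichever proves to give it is used in step 5.

## Route

Step 1
Reactants: 1 triethyl phosphonoacetate; 2 allyl bromide
Product: 3 ethyl 2-(diethoxyphosphoryl)pent-4-enoate
Conditions: NaH, THF, 0 °C; then 2, 0 °C → rt
Reagents that add atoms: none
Why: C-alkylation of the sodium phosphonoacetate carbanion; a slight excess of 1 limits dialkylation.

Step 2
Reactants: 3 ethyl 2-(diethoxyphosphoryl)pent-4-enoate; 4 acetaldehyde
Product: 5 ethyl (2E)-2-ethylidenepent-4-enoate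
Conditions: NaH, THF, 0 °C; then 4, −78 °C → rt
Reagents that add atoms: none
Why: Horner–Wadsworth–Emmons olefination; α-branched phosphonoacetates should give mainly the (E)-trisubstituted ester, with methyl trans to the ester as the later electrocyclisation needs.

Step 3
Reactants: 5 ethyl (2E)-2-ethylidenepent-4-enoate; 6 diethyl (methoxymethyl)phosphonate
Product: 7 diethyl [(3E)-3-ethylidene-1-methoxy-2-oxohex-5-en-1-yl]phosphonate
Conditions: 6 (2.1 equiv), LiN(iPr)2 (2.1 equiv), THF, −78 °C; then 5, −78 → −30 °C; aq NH4Cl
Reagents that add atoms: none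
Why: Claisen-type acylation of an α-alkoxy phosphonate carbanion by an ester; the second equivalent of carbanion stores the product as its enolate and so shields the enone from conjugate addition.

Step 4
Reactants: 7 diethyl [(3E)-3-ethylidene-1-methoxy-2-oxohex-5-en-1-yl]phosphonate; 8 3,4-dimethoxybenzaldehyde (veratraldehyde)
Product: 9 (1Z,4E)-1-(3,4-dimethoxyphenyl)-2-methoxy-4-(prop-2-en-1-yl)hexa-1,4-dien-3-one
Conditions: NaH, THF, 0 °C; then 8, 0 °C → rt
Reagents that add atoms: none
Why: Horner–Wadsworth–Emmons olefination of an aryl aldehyde with a stabilised α-methoxy-β-ketophosphonate; reversible addition should place the aryl group trans to the acyl group, which is the (1Z) enol ether, and any (1E) isomer is removed by chromatography.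

Step 5
Reactants: 9 (1Z,4E)-1-(3,4-dimethoxyphenyl)-2-methoxy-4-(prop-2-en-1-yl)hexa-1,4-dien-3-one
Product: 11 (3R,4S)-4-(3,4-dimethoxyphenyl)-5-methoxy-3-methyl-2-(prop-2-en-1-yl)cyclopentan-1-one (C2 and C5 not assigned), via triethylsilyl enol ether 10 (not isolated)
Conditions: Sc(OTf)3 (20 mol %), 2,6-bis(4-phenyl-4,5-dihydro-1,3-oxazol-2-yl)pyridine (22 mol %; the enantiomer that gives the drawn configuration), Et3SiH (3 equiv), 3 Å MS, MeCN, −20 °C → rt; then 1 M HCl, THF, 0 °C
Reagents that add atoms: none
Why: Proposed new method: trivalent scandium, held by the tridentate chiral ligand, should bind the C8 carbonyl and the C1 methoxy oxygen of 9 in a five-membered chelate and generate the pentadienyl cation, which closes by thermal conrotatory 4π electrocyclisation to form C6–C7 and the cyclopentane ring. The resulting oxyallyl cation is stabilised by the methoxy group and should live long enough to take hydride from Et3SiH; silyl transfer to oxygen frees the catalyst as enol ether 10, which aqueous acid converts into ketone 11. The closest known reactions are the silane-interrupted (reductive) Nazarov cyclisation under achiral Lewis acids and the scandium–pybox-catalysed asymmetric Nazarov cyclisation of α-alkoxy dienones; running both in one operation is the new part. The single ring closes in the conrotatory mode that orbital symmetry requires for a four-electron system. The relative configuration of C6 and C7 follows from conrotation acting on the (1Z,4E) geometry: both β-substituents point outward and so end trans. Their absolute sense is the direction of conrotation, which the ligand must impose on the chelated cation. C1 and C5 also become sp3 but stay enolisable and are re-set in steps 6 and 10. The step needs hydride capture to outrun proton loss, which the methoxy-stabilised cation, excess silane and low temperature should favour, and it needs the ligand-bound pathway to outrun any achiral background cyclisation.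

Step 6
Reactants: 11 (3R,4S)-4-(3,4-dimethoxyphenyl)-5-methoxy-3-methyl-2-(prop-2-en-1-yl)cyclopentan-1-one; 12 methoxyacetyl chloride
Product: 13 (2R,3S,4R)-3-(3,4-dimethoxyphenyl)-2-methoxy-2-(2-methoxyacetyl)-4-methyl-5-(prop-2-en-1-yl)cyclopentan-1-one (C5 epimers)
Conditions: LiN(SiMe3)2 (0.95 equiv), THF, −78 → 0 °C; MgBr2·OEt2 (1.1 equiv), −78 °C; then 12, −78 → −30 °C
Reagents that add atoms: none
Why: C-acylation of a ketone enolate by an acid chloride; equilibration should favour the enolate at the more acidic, methoxy-bearing C1 (lithium chelated by the methoxy oxygen), and magnesium favours C- over O-acylation. The acyl group should enter anti to the C7 aryl group, which sets C1 with acyl trans to aryl.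

Step 7
Reactants: 13 (2R,3S,4R)-3-(3,4-dimethoxyphenyl)-2-methoxy-2-(2-methoxyacetyl)-4-methyl-5-(prop-2-en-1-yl)cyclopentan-1-one
Product: 15 (1E)-3-[(1R,2S,3R)-2-(3,4-dimethoxyphenyl)-1-methoxy-3-methyl-5-oxo-4-(prop-2-en-1-yl)cyclopentyl]-2-methoxy-3-oxoprop-1-en-1-yl trifluoromethanesulfonate, via lithium formyl enolate 14 (not isolated)
Conditions: LiN(SiMe3)2 (1.0 equiv), THF, −78 °C; HCO2CH2CF3, −78 → −20 °C; then PhNTf2, −78 → 0 °C
Reagents that add atoms: 2,2,2-trifluoroethyl formate, O=COCC(F)(F)F; N-phenylbis(trifluoromethanesulfonimide), O=S(=O)(N(c1ccccc1)S(=O)(=O)C(F)(F)F)C(F)(F)F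
Why: Claisen formylation of the methoxyacetyl methylene, then O-sulfonylation of the chelated lithium enolate 14. The U-shaped chelate holds the enolate oxygen cis to the C2 carbonyl, so the triflate should form cis to C2, as ring closure will demand; one equivalent of base leaves C5 un-enolised.

Step 8
Reactants: 15 (1E)-3-[(1R,2S,3R)-2-(3,4-dimethoxyphenyl)-1-methoxy-3-methyl-5-oxo-4-(prop-2-en-1-yl)cyclopentyl]-2-methoxy-3-oxoprop-1-en-1-yl trifluoromethanesulfonate
Product: 16 (1E,3S)-3-[(1S,2S,3R)-2-(3,4-dimethoxyphenyl)-1-methoxy-3-methyl-5-oxo-4-(prop-2-en-1-yl)cyclopentyl]-3-hydroxy-2-methoxyprop-1-en-1-yl trifluoromethanesulfonate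
Conditions: NaBH4 (1.0 equiv), CeCl3·7H2O (1.2 equiv), MeOH/THF, −78 °C
Reagents that add atoms: none
Why: Luche 1,2-reduction; the C2 carbonyl, activated by the β-triflyloxy group, should react before the ring ketone, which sits between a quaternary and a tertiary carbon. Hydride should add anti to the C1–OMe bond with the C2 and C8 carbonyl dipoles opposed (1,2-induction from C1), which gives (S)-C2, the epimer the closed bicycle would not deliver.

Step 9
Reactants: 16 (1E,3S)-3-[(1S,2S,3R)-2-(3,4-dimethoxyphenyl)-1-methoxy-3-methyl-5-oxo-4-(prop-2-en-1-yl)cyclopentyl]-3-hydroxy-2-methoxyprop-1-en-1-yl trifluoromethanesulfonate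
Product: 17 (1E,3S)-3-[(tert-butyldimethylsilyl)oxy]-3-[(1S,2S,3R)-2-(3,4-dimethoxyphenyl)-1-methoxy-3-methyl-5-oxo-4-(prop-2-en-1-yl)cyclopentyl]-2-methoxyprop-1-en-1-yl trifluoromethanesulfonate
Conditions: TBSOTf, 2,6-lutidine, CH2Cl2, −78 → 0 °C
Reagents that add atoms: tert-butyldimethylsilyl trifluoromethanesulfonate, CC(C)(C)[Si](C)(C)OS(=O)(=O)C(F)(F)F
Why: Silylation of a hindered secondary alcohol with a silyl triflate; the ether blocks retro-aldol cleavage and allylic ionisation in the next step.

Step 10
Reactants: 17 (1E,3S)-3-[(tert-butyldimethylsilyl)oxy]-3-[(1S,2S,3R)-2-(3,4-dimethoxyphenyl)-1-methoxy-3-methyl-5-oxo-4-(prop-2-en-1-yl)cyclopentyl]-2-methoxyprop-1-en-1-yl trifluoromethanesulfonate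
Product: 18 (1S,2S,5S,6R,7S)-2-[(tert-butyldimethylsilyl)oxy]-7-(3,4-dimethoxyphenyl)-1,3-dimethoxy-6-methyl-5-(prop-2-en-1-yl)bicyclo[3.2.1]oct-3-en-8-one
Conditions: Pd2(dba)3 (5 mol %), XPhos (12 mol %), K3PO4 (3 equiv), toluene, 80 °C
Reagents that add atoms: none
Why: Palladium-catalysed intramolecular α-alkenylation of a ketone: oxidative addition of zerovalent palladium to the alkenyl triflate, enolisation at C5 (the only α-hydrogen) and C–C reductive elimination close the six-membered ring. The chain on C1 can reach only the face of C5 cis to the C6 methyl group, so C5 should become (S) with allyl trans to methyl.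

Step 11
Reactants: 18 (1S,2S,5S,6R,7S)-2-[(tert-butyldimethylsilyl)oxy]-7-(3,4-dimethoxyphenyl)-1,3-dimethoxy-6-methyl-5-(prop-2-en-1-yl)bicyclo[3.2.1]oct-3-en-8-one
Product: 19 (1S,2S,5S,6R,7S)-7-(3,4-dimethoxyphenyl)-2-hydroxy-1,3-dimethoxy-6-methyl-5-(prop-2-en-1-yl)bicyclo[3.2.1]oct-3-en-8-one
Conditions: Bu4NF, AcOH (1:1), THF, 0 °C → rt
Reagents that add atoms: none
Why: Fluoride cleavage of the silyl ether, buffered with acetic acid so that the β-hydroxy ketone does not open by retro-aldol reaction and the enol ether is not hydrolysed.

Step 12
Reactants: 19 (1S,2S,5S,6R,7S)-7-(3,4-dimethoxyphenyl)-2-hydroxy-1,3-dimethoxy-6-methyl-5-(prop-2-en-1-yl)bicyclo[3.2.1]oct-3-en-8-one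
Product: 20 (1S,2S,5S,6R,7S)-7-(3,4-dimethoxyphenyl)-1,3-dimethoxy-6-methyl-8-oxo-5-(prop-2-en-1-yl)bicyclo[3.2.1]oct-3-en-2-yl acetate
Conditions: Ac2O, DMAP (cat.), pyridine, CH2Cl2, 0 °C → rt
Reagents that add atoms: acetic anhydride, CC(=O)OC(C)=O
Why: DMAP-catalysed acylation of the axial secondary alcohol under mild, non-enolising conditions; no stereocentre is touched.

## Compound list

1 | triethyl phosphonoacetate | CCOC(=O)CP(=O)(OCC)OCC | starting material
2 | allyl bromide | C=CCBr | starting material
3 | ethyl 2-(diethoxyphosphoryl)pent-4-enoate | C=CCC(C(=O)OCC)P(=O)(OCC)OCC | intermediate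
4 | acetaldehyde | CC=O | starting material
5 | ethyl (2E)-2-ethylidenepent-4-enoate | C=CC/C(=C\C)C(=O)OCC | intermediate
6 | diethyl (methoxymethyl)phosphonate | COCP(=O)(OCC)OCC | starting material
7 | diethyl [(3E)-3-ethylidene-1-methoxy-2-oxohex-5-en-1-yl]phosphonate | C=CC/C(=C\C)C(=O)C(OC)P(=O)(OCC)OCC | intermediate
8 | 3,4-dimethoxybenzaldehyde (veratraldehyde) | COc1ccc(C=O)cc1OC | starting material
9 | (1Z,4E)-1-(3,4-dimethoxyphenyl)-2-methoxy-4-(prop-2-en-1-yl)hexa-1,4-dien-3-one | C=CC/C(=C\C)C(=O)/C(OC)=C/c1ccc(OC)c(OC)c1 | intermediate
10 | triethyl{[(3R,4S)-4-(3,4-dimethoxyphenyl)-5-methoxy-3-methyl-2-(prop-2-en-1-yl)cyclopent-1-en-1-yl]oxy}silane (C5 not assigned) | C=CCC1=C(O[Si](CC)(CC)CC)C(OC)[C@H](c2ccc(OC)c(OC)c2)[C@H]1C | intermediate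
11 | (3R,4S)-4-(3,4-dimethoxyphenyl)-5-methoxy-3-methyl-2-(prop-2-en-1-yl)cyclopentan-1-one (aryl and methyl trans; C2 and C5 not assigned) | C=CCC1C(=O)C(OC)[C@H](c2ccc(OC)c(OC)c2)[C@H]1C | intermediate
12 | methoxyacetyl chloride | COCC(Cl)=O | starting material
13 | (2R,3S,4R)-3-(3,4-dimethoxyphenyl)-2-methoxy-2-(2-methoxyacetyl)-4-methyl-5-(prop-2-en-1-yl)cyclopentan-1-one (C5 epimers) | C=CCC1C(=O)[C@@](OC)(C(=O)COC)[C@H](c2ccc(OC)c(OC)c2)[C@H]1C | intermediate
14 | lithium (1E)-3-[(1R,2S,3R)-2-(3,4-dimethoxyphenyl)-1-methoxy-3-methyl-5-oxo-4-(prop-2-en-1-yl)cyclopentyl]-2-methoxy-3-oxoprop-1-en-1-olate (chelated enolate, oxygen cis to the C2 carbonyl) | C=CCC1C(=O)[C@@](OC)(C(=O)/C(OC)=C\[O-])[C@H](c2ccc(OC)c(OC)c2)[C@H]1C.[Li+] | intermediate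
15 | (1E)-3-[(1R,2S,3R)-2-(3,4-dimethoxyphenyl)-1-methoxy-3-methyl-5-oxo-4-(prop-2-en-1-yl)cyclopentyl]-2-methoxy-3-oxoprop-1-en-1-yl trifluoromethanesulfonate (triflate cis to the C2 carbonyl) | C=CCC1C(=O)[C@@](OC)(C(=O)/C(OC)=C\OS(=O)(=O)C(F)(F)F)[C@H](c2ccc(OC)c(OC)c2)[C@H]1C | intermediate
16 | (1E,3S)-3-[(1S,2S,3R)-2-(3,4-dimethoxyphenyl)-1-methoxy-3-methyl-5-oxo-4-(prop-2-en-1-yl)cyclopentyl]-3-hydroxy-2-methoxyprop-1-en-1-yl trifluoromethanesulfonate | C=CCC1C(=O)[C@@](OC)([C@@H](O)/C(OC)=C\OS(=O)(=O)C(F)(F)F)[C@H](c2ccc(OC)c(OC)c2)[C@H]1C | intermediate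
17 | (1E,3S)-3-[(tert-butyldimethylsilyl)oxy]-3-[(1S,2S,3R)-2-(3,4-dimethoxyphenyl)-1-methoxy-3-methyl-5-oxo-4-(prop-2-en-1-yl)cyclopentyl]-2-methoxyprop-1-en-1-yl trifluoromethanesulfonate | C=CCC1C(=O)[C@@](OC)([C@@H](O[Si](C)(C)C(C)(C)C)/C(OC)=C\OS(=O)(=O)C(F)(F)F)[C@H](c2ccc(OC)c(OC)c2)[C@H]1C | intermediate
18 | (1S,2S,5S,6R,7S)-2-[(tert-butyldimethylsilyl)oxy]-7-(3,4-dimethoxyphenyl)-1,3-dimethoxy-6-methyl-5-(prop-2-en-1-yl)bicyclo[3.2.1]oct-3-en-8-one | C=CC[C@]12C=C(OC)[C@H](O[Si](C)(C)C(C)(C)C)[C@](OC)(C1=O)[C@H](c1ccc(OC)c(OC)c1)[C@H]2C | intermediate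
19 | (1S,2S,5S,6R,7S)-7-(3,4-dimethoxyphenyl)-2-hydroxy-1,3-dimethoxy-6-methyl-5-(prop-2-en-1-yl)bicyclo[3.2.1]oct-3-en-8-one | C=CC[C@]12C=C(OC)[C@H](O)[C@](OC)(C1=O)[C@H](c1ccc(OC)c(OC)c1)[C@H]2C | intermediate
20 | (1S,2S,5S,6R,7S)-7-(3,4-dimethoxyphenyl)-1,3-dimethoxy-6-methyl-8-oxo-5-(prop-2-en-1-yl)bicyclo[3.2.1]oct-3-en-2-yl acetate | C=CC[C@]12C=C(OC)[C@H](OC(C)=O)[C@](OC)(C1=O)[C@H](c1ccc(OC)c(OC)c1)[C@H]2C | target

## Step count and least certain steps

Total: 12 steps. Longest linear sequence: 12 steps (1 → 20); the other starting materials enter as single reagents.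

**Step 5 (key step, proposed new method).**
- What may go wrong: proton loss from the oxyallyl cation may outrun hydride transfer and give a cyclopentenone with one β-stereocentre erased; silyl triflate formed from the silane and Sc(OTf)3 may drive a racemic background cyclisation; the ligand may discriminate the two conrotation senses poorly; or the dienone may be reduced by ionic hydrogenation before it cyclises.
- Fallback (known chemistry): from 9, run the established achiral silane-interrupted Nazarov cyclisation (BF3·OEt2, Et3SiH, CH2Cl2, −78 °C; acidic work-up; DBU equilibration to the all-trans ketone). This gives the racemate, that is 11 together with its mirror image (3S,4R)-4-(3,4-dimethoxyphenyl)-5-methoxy-3-methyl-2-(prop-2-en-1-yl)cyclopentan-1-one F1. The enantiomers are separated by preparative chromatography on a chiral stationary phase, and the route is rejoined at 11.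

**Step 6.**
- What may go wrong: enolisation on the allyl side (C5) under kinetic control, or O-acylation of the congested tetrasubstituted enolate to an enol ester.
- Fallback: from 11, add the equilibrated lithium enolate to methoxyacetaldehyde (C-selective and reversible) to give (2S,3S,4R)-3-(3,4-dimethoxyphenyl)-2-(1-hydroxy-2-methoxyethyl)-2-methoxy-4-methyl-5-(prop-2-en-1-yl)cyclopentan-1-one F2, then oxidise the carbinol with Dess–Martin periodinane to return at 13.

**Step 7.**
- What may go wrong: deprotonation at C5 followed by premature vinylogous substitution to a bicyclic enedione; retro-Claisen cleavage of the non-enolisable 1,3-diketone by trifluoroethoxide; or loss of the cis geometry by addition–elimination at C4.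
- Fallback: from 13, condense under neutral conditions with tert-butoxybis(dimethylamino)methane to the enaminone 2-[3-(dimethylamino)-2-methoxyprop-2-enoyl]-3-(3,4-dimethoxyphenyl)-2-methoxy-4-methyl-5-(prop-2-en-1-yl)cyclopentan-1-one F3. Hydrolyse it with dilute acid to the chelated hydroxymethylene diketone 2-[(2E)-3-hydroxy-2-methoxyprop-2-enoyl]-3-(3,4-dimethoxyphenyl)-2-methoxy-4-methyl-5-(prop-2-en-1-yl)cyclopentan-1-one F4. Triflate its sodium chelate (NaH, PhNTf2) to return at 15.

**Step 8.**
- What may go wrong: competing reduction of the C8 ring ketone, hydride attack on the wrong face of C2 if chelation through the methoxy group takes over, or conjugate displacement of the triflate.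
- Fallback: replace substrate control by reagent control. From 15, carry out a Corey–Bakshi–Shibata reduction (oxazaborolidine catalyst of the matched hand, catecholborane, −78 °C), which returns directly at 16 and makes no new compound.

**Step 10.**
- What may go wrong: slow C–C reductive elimination at the congested C5 next to the cis methyl group, which would allow protodetriflation, β-hydride elimination from the palladium enolate to an enone, or S–O cleavage of the triflate by base.
- Fallback: from 17, brominate the C5 enolate (LiN(SiMe3)2, N-bromosuccinimide) to the α-bromo ketone (1E,3S)-3-[(1S,2S,3R)-4-bromo-2-(3,4-dimethoxyphenyl)-1-methoxy-3-methyl-5-oxo-4-(prop-2-en-1-yl)cyclopentyl]-3-[(tert-butyldimethylsilyl)oxy]-2-methoxyprop-1-en-1-yl trifluoromethanesulfonate F5. Close the ring by nickel-catalysed reductive cross-electrophile coupling (NiBr2(dme), 4,4'-di-tert-butyl-2,2'-bipyridine, Zn, DMA), in which a tertiary α-keto radical is captured by the alkenylnickel species, to return at 18.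

## Further compounds

F1 | step 5 | (3S,4R)-4-(3,4-dimethoxyphenyl)-5-methoxy-3-methyl-2-(prop-2-en-1-yl)cyclopentan-1-one | C=CCC1C(=O)C(OC)[C@@H](c2ccc(OC)c(OC)c2)[C@@H]1C
F2 | step 6 | (2S,3S,4R)-3-(3,4-dimethoxyphenyl)-2-(1-hydroxy-2-methoxyethyl)-2-methoxy-4-methyl-5-(prop-2-en-1-yl)cyclopentan-1-one | C=CCC1C(=O)[C@@](OC)(C(O)COC)[C@H](c2ccc(OC)c(OC)c2)[C@H]1C
F3 | step 7 | (2R,3S,4R)-2-[3-(dimethylamino)-2-methoxyprop-2-enoyl]-3-(3,4-dimethoxyphenyl)-2-methoxy-4-methyl-5-(prop-2-en-1-yl)cyclopentan-1-one | C=CCC1C(=O)[C@@](OC)(C(=O)C(OC)=CN(C)C)[C@H](c2ccc(OC)c(OC)c2)[C@H]1C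
F4 | step 7 | (2R,3S,4R)-2-[(2E)-3-hydroxy-2-methoxyprop-2-enoyl]-3-(3,4-dimethoxyphenyl)-2-methoxy-4-methyl-5-(prop-2-en-1-yl)cyclopentan-1-one | C=CCC1C(=O)[C@@](OC)(C(=O)/C(OC)=C\O)[C@H](c2ccc(OC)c(OC)c2)[C@H]1C
F0 | step 8 | none | none
F5 | step 10 | (1E,3S)-3-[(1S,2S,3R)-4-bromo-2-(3,4-dimethoxyphenyl)-1-methoxy-3-methyl-5-oxo-4-(prop-2-en-1-yl)cyclopentyl]-3-[(tert-butyldimethylsilyl)oxy]-2-methoxyprop-1-en-1-yl trifluoromethanesulfonate | C=CCC1(Br)C(=O)[C@@](OC)([C@@H](O[Si](C)(C)C(C)(C)C)/C(OC)=C\OS(=O)(=O)C(F)(F)F)[C@H](c2ccc(OC)c(OC)c2)[C@H]1C
A1 | alternative 1 | 5-allyl-2-(tert-butyldimethylsilyloxy)-7-(3,4-dimethoxyphenyl)-1,3-dimethoxy-6-methylbicyclo[3.2.1]oct-3-en-8-one (same compound as 18) | C=CC[C@]12C=C(OC)[C@H](O[Si](C)(C)C(C)(C)C)[C@](OC)(C1=O)[C@H](c1ccc(OC)c(OC)c1)[C@H]2C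
A2 | alternative 2 | 2-acetoxy-5-allyl-7-(3,4-dimethoxyphenyl)-1-methoxy-6-methylbicyclo[3.2.1]octane-3,8-dione (configured as 20 at C1, C2, C5, C6 and C7) | C=CC[C@]12CC(=O)[C@H](OC(C)=O)[C@](OC)(C1=O)[C@H](c1ccc(OC)c(OC)c1)[C@H]2C
A3 | alternative 3 | 5-allyl-7-(3,4-dimethoxyphenyl)-8-hydroxy-1,3-dimethoxy-6-methylbicyclo[3.2.1]oct-3-en-2-one (C8 hydroxyl on the side away from the C6–C7 bridge) | C=CC[C@]12C=C(OC)C(=O)[C@](OC)([C@@H]1O)[C@H](c1ccc(OC)c(OC)c1)[C@H]2C
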